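Beside this flask stands a neighbour with 0.64 M of substrate, and I want one number that serves both.

substrate 1.6 M; partner 1.76 M; precatalyst 1.6 mM; time 1.0 min

* at 1.0 min, what has stopped the reaction, if anything has (the partner has run out first / it is still moving / forward and back rates have come level / all of the substrate has reacted / no working catalyst is left)
* how much target there is at 1.0 min, in percent of the substrate charged

    substrate + free catalyst ⇌ catalyst intermediate A (K1 = 0.55 M⁻¹, k1 = 203 M⁻¹ s⁻¹)
    partner + catalyst intermediate A → catalyst intermediate B (k2 = 66.3 M⁻¹ s⁻¹)
    catalyst intermediate B ⇌ by-product + catalyst intermediate C (K3 = 120 M, k3 = 57.2 s⁻¹)
    catalyst intermediate C → free catalyst + target (k4 = 122 s⁻¹)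
    target + by-product → side product (k5 = 0.0363 M⁻¹ s⁻¹)
    partner + precatalyst → free catalyst + spent reagent (k6 = 0.0581 M⁻¹ s⁻¹)

Free catalyst binds substrate, partner joins, by-product leaves and target comes off. Target and by-product can then combine to side product.

Which reagent is short? The substrate is, at 1.6 M, less than the 1.76 M of partner, so it is the limiting reagent. Its balance is simple: substrate lost appears as target plus side product, since bound forms hold at most 1.6 mM, far less than the charge. Each turn gives one target and one by-product, and the side step removes one of each. So [by-product] tracks [target], and the loss of target goes with [target] squared.

How fast is that loss? I take the side half-time, 17.2 s: the time in which the side step halves target and by-product if the whole charge stood as those two. The share of such a charge left after a time t is then the half-time divided by the half-time plus t. This half-time is shorter than the run, and the share at 1.0 min is 22.3%.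

Is the charge made that early? No. The precatalyst, with partner at its charge, has a half-life of 6.78 s, shorter than the run. With fresh reagents and steady intermediates, I reckon a turnover of 21.2 s⁻¹ per catalyst. At that pace the charge needs 47.1 s, shorter than the run, but I expect the pace to fall as reagents fall. So I expect this flask still moving at 1.0 min. The making takes longer than the side half-time, so I expect target above 22.3%.

The forecast says it is still moving and 38%, holding that “The slow-looking target + by-product step matters at these molar concentrations”.

The simulation gives it is still moving, with 38.4% of target, above my 22.3%, and 32% of substrate left.

This flask is not at rest: a share moved by 31 percentage points over the second half of the time. At 10.0 min target stands at 3.89%, side product at 96.0% and substrate at 0.0758%. The side half-time gives 2.79% for that time, against the computed 3.89%.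

In the neighbour flask the side half-time becomes 43.0 s, and the share at 1.0 min becomes 41.7%. The computed target in that neighbour flask is 59.5%, with 9.8% of its substrate left.

All constants are invented, and the outcome is calculated.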